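## The problem

The target is a daucane-type hydroazulene. A seven-membered ring (C1 anisoyloxy, C2, C3 methyl, C4, C5 acetoxy, C6, C10) is trans-fused along C6–C10 to a cyclopentane (C6, C7, C8, C9, C10). It has five stereocentres: three contiguous ones at the ring fusion (C9, C10, C6) and one on each side of them (C1, C5). C6 is quaternary and cannot be corrected later, so it must be set by an enantioselective step. The other four should be relayed from it: C10–H trans to the C6 methyl, the C9 hydroxyl cis to that methyl, the C1 oxygen anti to the C9 hydroxyl, and the C5 oxygen cis to the C6 methyl. The two secondary alcohols carry different esters and must be told apart; C5 is neopentyl and allylic, C1 is homoallylic and next to the ring fusion. The sensitive groups are the allylic acetate (ionisation, vinylogous elimination), the tertiary C9 alcohol (β to C1, so retro-aldol or dehydration whenever C1 is a ketone) and the C3=C4 alkene, which can migrate. The enabling feature is that the C1 and C5 oxygens are 1,5-related through C2–C3–C4 and C3 bears a one-carbon branch. Reconnecting C2 to C5 and removing C3 with its branch and C4 leaves a cyclopentane-1,3-dione (C1, C2, C5, C6, C10) and a three-carbon cumulene, which is the pattern of a de Mayo ring expansion.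

## Retrosynthesis

**Esters and C5 carbinol (26 ⇒ 25 ⇒ 24).** The C5–O acetyl bond and the C5–H bond are cut last. Acetylating 25 when the only other free hydroxyl is tertiary needs no protecting group. Reducing enone 24 on the rigid bicycle lets the C6 methyl decide the C5 configuration, which a monocyclic precursor could not do.

**C3=C4 alkene (24 ⇒ 22).** The alkene is taken back to the saturated C5 ketone 22. The more direct alternative is to carry the exocyclic methylene of the photoproduct and isomerise it into conjugation. It was rejected because an alkene at C3 makes C2 and C4 doubly activated, and any enolate chemistry at C1 would then move the alkene or form a vinylogous diketonate. In 22 the C5 carbonyl can enolise only towards C4, since C6 is quaternary, so dehydrogenation can only give the C3=C4 enone.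

**C1 oxygen (22 ⇒ 20 + 21 ⇒ 19).** The anisoate comes from diol 20 and acid chloride 21; the secondary C1 hydroxyl reacts and the tertiary C9 hydroxyl does not. Diol 20 comes from ketol 19 by hydride delivery from the C9 hydroxyl. This one operation sets C1 and also distinguishes the C1 ketone (β to a hydroxyl) from the C5 ketone (neopentyl, not β to a hydroxyl).

**Five-membered ring (19 ⇒ 18).** The C9–C10 bond is cut by a retro-aldol to triketone 18. The alternative of adding an isopropyl nucleophile to a ring ketone would need a different side chain and more steps. The forward aldol has to give the ring-fused ketol and the trans ring fusion; both rest on reversibility, and this is the weakest step after the key step.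

**Saturation and unmasking (18 ⇒ 16).** Triketone 18 comes from the methylene dione 16 by alkene hydrogenation and dioxolane hydrolysis. The methylene carbon becomes the C3 methyl, and the temporary C3 stereocentre is erased when the alkene is reinstated.

**Seven-membered ring (16 ⇒ 13 + 14).** Bonds C2–C3 and C4–C5 are cut and C2–C5 is reconnected, giving cyclopentane-1,3-dione 13 and allene 14. A Dieckmann or metathesis closure of the seven-membered ring would need a long acyclic precursor with the quaternary centre in mid-chain. This cut reduces the problem to a five-membered ring with one stereocentre. The forward reaction only has to be head-to-head.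

**Dione oxidation level (13 ⇒ 12 ⇒ 11 ⇒ 9).** The 1,3-dione is traced through epoxy ketone 12 and enone 11 to cyclopentanone 9. Each step is a functional-group change next to the preset quaternary centre. The regiochemistry is forced because the ketone can be desaturated only away from that centre.

**Quaternary centre (9 ⇒ 7).** The C6–methyl bond is cut, which leads to the β-substituted cyclopentenone 7 and a catalytic enantioselective methyl conjugate addition. An auxiliary-based alkylation would be longer.

**Side chain (7 ⇒ 3 + 4; 3 ⇒ 1).** The C6–C7 bond is cut to vinylogous ester 4 and bromo ketal 3. Bromo ketal 3 is one operation from vinyl ketone 1 and carries C7, C8, C9 and the isopropyl group with C9 already masked.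

## Roads not taken

**Alternative 1:** chiral-pool ring contraction. The cut is C6–C10. Forward, a six-membered α-diazo ketone built from a terpene of the chiral pool is photolysed; nitrogen is lost, the quaternary carbon migrates with retention, and the ketene is trapped as cyclopentane ester A1.
- Merits: the absolute configuration is bought and not made, and C6, C9 and C10 sit in one small ring before any large ring exists.
- Weak points: A1 has hydrogen where C9 needs a hydroxyl, so a late oxidation or an alkene-shift and epoxide detour is required. The whole C2–C4 bridge must still be annulated between two neopentyl positions.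
- Comparison: this road is better on absolute stereochemistry, since the chosen plan depends on a catalytic step that is least selective on five-membered enones. It also does not leave the ring fusion to an aldol equilibrium. The chosen plan sets against this that one photochemical step delivers the complete seven-membered ring with both oxygens in place, and that C9 arrives at the correct oxidation level.

**Alternative 2:** conjugate addition with aldol trapping. The cuts are C6–CH3 and C10–C1. Forward, a methylaluminium reagent adds to a cyclopentenone under copper catalysis and the enolate is trapped by an aldehyde to give A2, which holds C6, C10 and C1.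
- Merits: it is convergent. The C3=C4 alkene arrives with fixed geometry as a vinyl iodide. The C5 carbinol would form during an intramolecular Nozaki–Hiyama–Kishi closure. The C9 ketone of A2 can later take an isopropyl nucleophile anti to the angular methyl, which is the more reliable way to set C9.
- Weak points: the aldol diastereoselectivity at C1 is uncertain. The seven-membered closure is onto a neopentyl aldehyde with uncertain C5 control. The isopropyl addition is to an enolisable, β-oxygenated cyclopentanone. Several protecting groups are needed.
- Comparison: this road is as good or better for C9 and for the placement of the alkene. The chosen plan sets against it a ring expansion that needs no medium-ring cyclisation, fewer protecting groups, and differentiation of C1 from C5 by the substrate itself.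

**Alternative 3:** divinylcyclopropane Cope rearrangement. The cut is C5–C6, with C1–C3 of a cyclopropane broken. Forward, a cis-divinylcyclopropane rearranges through a boat transition state to the bicyclic cycloheptadiene A3.
- Merits: A3 already contains the C5 acetate, the C3=C4 alkene, the quaternary C6 and a regiodefined C1 enol ether. The chosen plan needs steps 8 and 12–14 for the same features.
- Weak points: the precursor is a cyclopropane with a tetrasubstituted cyclopentenyl arm and an enol acetate of defined geometry, and it must be made cis and diastereoselectively relative to C9. Forming a quaternary centre at a fully substituted alkene terminus slows the rearrangement and invites hydrogen-shift side reactions. The ring fusion would depend on an enol ether protonation.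
- Comparison: this road is better in functional-group economy after the key step. The chosen plan sets against it a key-step precursor that is available in six routine steps and a key reaction that needs only one selectivity.

Key step: step 7

## Route

Assumption: 4-methylpent-1-en-3-one (1) is treated as a purchasable vinyl ketone.
Remark: locants C1–C10 are those defined above; compounds 17–20, 22 and 23 are mixtures of C3 epimers, a centre that is erased in step 12.

Step 1
Reactants: 1 4-methylpent-1-en-3-one
Product: 3 2-(2-bromoethyl)-2-(propan-2-yl)-1,3-dioxolane, via 1-bromo-4-methylpentan-3-one 2 (not isolated)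
Conditions: HBr (gas), CH2Cl2, 0 °C; then ethylene glycol, 4 Å MS, rt
Reagents that add atoms: hydrogen bromide, Br; ethylene glycol, OCCO
Why: Conjugate hydrobromination of the vinyl ketone followed by acid-catalysed ketalisation, as used for the lower homologue from methyl vinyl ketone; the dioxolane masks the C9 carbonyl through the organometallic and photochemical steps.

Step 2
Reactants: 3 2-(2-bromoethyl)-2-(propan-2-yl)-1,3-dioxolane; 4 3-ethoxycyclopent-2-en-1-one
Product: 7 3-{2-[2-(propan-2-yl)-1,3-dioxolan-2-yl]ethyl}cyclopent-2-en-1-one, via Grignard reagent 5 (not isolated), via tertiary allylic alcohol adduct 6 (not isolated)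
Conditions: Mg, THF, 25 °C; then 4, 0 °C; then 1 M HCl, 0 °C, short contact
Reagents that add atoms: water, O
Why: Stork–Danheiser sequence: 1,2-addition of the Grignard reagent to the vinylogous ester, then acid-induced loss of ethanol with carbonyl transposition gives the 3-alkyl enone. Brief cold dilute acid should spare the hindered dioxolane.

Step 3
Reactants: 7 3-{2-[2-(propan-2-yl)-1,3-dioxolan-2-yl]ethyl}cyclopent-2-en-1-one
Product: 9 (S)-3-methyl-3-{2-[2-(propan-2-yl)-1,3-dioxolan-2-yl]ethyl}cyclopentan-1-one, via dimethylaluminium enolate 8 (not isolated)
Conditions: Me3Al (2 equiv), Cu(OTf)2 (5 mol%), chiral binaphthol-derived phosphoramidite (10 mol%), Et2O, −30 °C; then aq. KNaC4H4O6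
Reagents that add atoms: trimethylaluminium, C[Al](C)C
Why: Copper-catalysed asymmetric conjugate addition of a methylaluminium reagent to a β-substituted cyclopentenone, a known route to all-carbon quaternary centres. C6 is set by the catalyst, and the ligand antipode that delivers methyl to the enone face leading to (S) is used.

Step 4
Reactants: 9 (S)-3-methyl-3-{2-[2-(propan-2-yl)-1,3-dioxolan-2-yl]ethyl}cyclopentan-1-one
Product: 11 (S)-4-methyl-4-{2-[2-(propan-2-yl)-1,3-dioxolan-2-yl]ethyl}cyclopent-2-en-1-one, via trimethylsilyl enol ether 10 (not isolated)
Conditions: LiN(i-Pr)2, Me3SiCl, THF, −78 °C; then Pd(OAc)2 (1.05 equiv), MeCN, rt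
Reagents that add atoms: none
Why: Saegusa–Ito dehydrogenation. Kinetic deprotonation occurs at the CH2 remote from the quaternary carbon, and only that enol ether has a β-hydrogen for the palladium elimination, so only one enone can form.

Step 5
Reactants: 11 (S)-4-methyl-4-{2-[2-(propan-2-yl)-1,3-dioxolan-2-yl]ethyl}cyclopent-2-en-1-one
Product: 12 (4S)-4-methyl-4-{2-[2-(propan-2-yl)-1,3-dioxolan-2-yl]ethyl}-6-oxabicyclo[3.1.0]hexan-2-one (both epoxide diastereomers)
Conditions: H2O2 (30% aq.), NaOH (cat.), MeOH, 0 °C
Reagents that add atoms: hydrogen peroxide, OO
Why: Weitz–Scheffer nucleophilic epoxidation of the enone. The epoxide configuration is irrelevant because both epoxide carbons lose their stereochemistry in step 6.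

Step 6
Reactants: 12 (4S)-4-methyl-4-{2-[2-(propan-2-yl)-1,3-dioxolan-2-yl]ethyl}-6-oxabicyclo[3.1.0]hexan-2-one
Product: 13 (S)-4-methyl-4-{2-[2-(propan-2-yl)-1,3-dioxolan-2-yl]ethyl}cyclopentane-1,3-dione
Conditions: Pd(PPh3)4 (5 mol%), Ph2PCH2CH2PPh2 (5 mol%), toluene, 90 °C
Reagents that add atoms: none
Why: Isomerisation of an α,β-epoxy ketone to a 1,3-diketone by zerovalent palladium (oxidative addition at the Cα–O bond, β-hydride elimination from the carbinol carbon, tautomerisation). The product is obtained as the enolised dione.

Step 7
Reactants: 13 (S)-4-methyl-4-{2-[2-(propan-2-yl)-1,3-dioxolan-2-yl]ethyl}cyclopentane-1,3-dione; 14 allene (propa-1,2-diene)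
Product: 16 (6S)-6-methyl-3-methylidene-6-{2-[2-(propan-2-yl)-1,3-dioxolan-2-yl]ethyl}cycloheptane-1,5-dione, via cyclobutanol photoadduct 15 (not isolated)
Conditions: 14 (10 equiv), CH2Cl2, −78 °C, hν (medium-pressure Hg lamp, Vycor filter, λ > 250 nm), to about 80% conversion; then warm to rt
Reagents that add atoms: none
Why: De Mayo reaction. The dione is irradiated as its enol, a β-hydroxy enone, whose triplet adds to allene stepwise through a 1,4-diradical; spin inversion and radical recombination close the four-membered ring with the central allene carbon (C3) on C2 and the terminal carbon (C4) on C5. The resulting bicyclo[3.2.0]heptane 15 is a strained β-hydroxy ketone, and retro-aldol cleavage of the shared C2–C5 bond merges the four- and five-membered rings into the seven-membered 1,5-dione, so the large ring arises by fragmentation of a bicycle and not by end-to-end closure. The closest known reactions are the de Mayo ring expansion of enolised cyclic 1,3-diketones with alkenes and the head-to-head photocycloaddition of cyclic enones to allene. No new stereocentre survives: the two cyclobutane centres of 15 become a carbonyl carbon and a CH2 group, and the quaternary C6 is a spectator. The one selectivity needed is head-to-head regiochemistry, the normal sense for enone–allene additions; either enol tautomer then gives the same 16, because the methylene carbon ends up midway between the two carbonyls in both cases. Irradiating where the enol absorbs far more strongly than the product ketones and stopping short of full conversion protect 16 from secondary photoreactions, and any drift of the exocyclic alkene into conjugation is harmless because step 8 saturates it.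

Step 8
Reactants: 16 (6S)-6-methyl-3-methylidene-6-{2-[2-(propan-2-yl)-1,3-dioxolan-2-yl]ethyl}cycloheptane-1,5-dione
Product: 18 (6S)-3,6-dimethyl-6-(4-methyl-3-oxopentyl)cycloheptane-1,5-dione (C3 epimers), via saturated dioxolane dione 17 (not isolated)
Conditions: H2 (1 atm), Pd/C, THF, rt; then 2 M HCl added, rt
Reagents that add atoms: water, O
Why: Heterogeneous hydrogenation of the 1,1-disubstituted alkene followed by acid hydrolysis of the dioxolane. Saturating C3 removes the doubly activated allylic CH2 groups, so the basic step that follows can neither move an alkene into conjugation nor form a vinylogous diketonate.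

Step 9
Reactants: 18 (6S)-3,6-dimethyl-6-(4-methyl-3-oxopentyl)cycloheptane-1,5-dione
Product: 19 trans-fused ketol, (6S,9R,10R)-9-hydroxy-3,6-dimethyl-9-(propan-2-yl)hydroazulene-1,5-dione (locants of the text; C9 hydroxyl cis to the C6 methyl, C10–H trans to it)
Conditions: NaOMe (0.2 equiv), MeOH, 0 °C to rt, monitored and quenched before dehydration
Reagents that add atoms: none
Why: Reversible intramolecular aldol addition of a 1,6-diketone (5-enolexo-exo-trig): only the C10 enolate reaches the C9 carbonyl through an unstrained ring-fused transition state. Because the aldol is reversible and C10 stays epimerisable, the ketol should settle in the arrangement with the isopropyl group anti to the C10–C1 bond and a trans ring fusion, which places the C9 hydroxyl cis to the C6 methyl and hydrogen-bonded to the C1 carbonyl.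

Step 10
Reactants: 19 trans-fused ketol
Product: 20 (1S,6S,9R,10S)-1,9-dihydroxy-3,6-dimethyl-9-(propan-2-yl)hydroazulen-5-one (C1 hydroxyl anti to the C9 hydroxyl, cis to C10–H)
Conditions: Me4NBH(OAc)3, MeCN/AcOH (1:1), −20 °C to rt
Reagents that add atoms: none
Why: Evans–Saksena hydroxyl-directed reduction: the C9 hydroxyl exchanges onto boron and hydride is delivered intramolecularly to C1 from the face of the C9 oxygen through a six-membered transition state, giving the 1,3-anti diol. The C5 ketone is neopentyl and not β to a hydroxyl, so it is left alone.

Step 11
Reactants: 20 (1S,6S,9R,10S)-1,9-dihydroxy-3,6-dimethyl-9-(propan-2-yl)hydroazulen-5-one; 21 4-methoxybenzoyl chloride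
Product: 22 (1S,6S,9R,10S)-9-hydroxy-3,6-dimethyl-5-oxo-9-(propan-2-yl)hydroazulen-1-yl 4-methoxybenzoate
Conditions: 21, Et3N, 4-(dimethylamino)pyridine (cat.), CH2Cl2, 0 °C to rt
Reagents that add atoms: none
Why: Nucleophile-catalysed acylation of the secondary C1 alcohol; the tertiary, hindered C9 alcohol does not compete under these conditions.

Step 12
Reactants: 22 (1S,6S,9R,10S)-9-hydroxy-3,6-dimethyl-5-oxo-9-(propan-2-yl)hydroazulen-1-yl 4-methoxybenzoate
Product: 24 (1S,6S,9R,10S)-9-hydroxy-3,6-dimethyl-5-oxo-9-(propan-2-yl)hydroazul-3-en-1-yl 4-methoxybenzoate (C3=C4 enone), via bis(trimethylsilyl) intermediate 23 (not isolated)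
Conditions: Me3SiOTf, Et3N, CH2Cl2, 0 °C; then Pd(OAc)2 (1.1 equiv), MeCN, rt; then 1 M HCl work-up
Reagents that add atoms: none
Why: Saegusa–Ito dehydrogenation: the C5 ketone can enolise only towards C4, so the enol silane and hence the C3=C4 enone are regiochemically unambiguous, and both C3 epimers converge. The C9 hydroxyl is silylated in passing and freed again on acidic work-up.

Step 13
Reactants: 24 C3=C4 enone
Product: 25 (1S,5S,6S,9R,10S)-5,9-dihydroxy-3,6-dimethyl-9-(propan-2-yl)hydroazul-3-en-1-yl 4-methoxybenzoate (C5 hydroxyl cis to the C6 methyl)
Conditions: NaBH4, CeCl3·7H2O, MeOH, −78 to 0 °C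
Reagents that add atoms: none
Why: Luche 1,2-reduction of the enone; hydride should approach C5 from the face opposite the axial C6 methyl on the neighbouring carbon, giving the alcohol cis to that methyl. The aryl ester is inert to the reagent.

Step 14
Reactants: 25 (1S,5S,6S,9R,10S)-5,9-dihydroxy-3,6-dimethyl-9-(propan-2-yl)hydroazul-3-en-1-yl 4-methoxybenzoate
Product: 26 target, (1S,5S,6S,9R,10S)-5-acetoxy-9-hydroxy-3,6-dimethyl-9-(propan-2-yl)hydroazul-3-en-1-yl 4-methoxybenzoate
Conditions: Ac2O, pyridine, 4-(dimethylamino)pyridine (cat.), CH2Cl2, rt
Reagents that add atoms: acetic anhydride, CC(=O)OC(C)=O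
Why: Acetylation of the secondary allylic alcohol; the tertiary C9 hydroxyl, flanked by the isopropyl group and the ring fusion, should remain free at room temperature with limited anhydride.

## Compound list

1 | 4-methylpent-1-en-3-one | CC(C)C(=O)C=C | starting material
2 | 1-bromo-4-methylpentan-3-one | CC(C)C(=O)CCBr | intermediate
3 | 2-(2-bromoethyl)-2-(propan-2-yl)-1,3-dioxolane | CC(C)C1(CCBr)OCCO1 | intermediate
4 | 3-ethoxycyclopent-2-en-1-one | CCOC1=CC(=O)CC1 | starting material
5 | {2-[2-(propan-2-yl)-1,3-dioxolan-2-yl]ethyl}magnesium bromide | CC(C)C1(CC[Mg]Br)OCCO1 | intermediate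
6 | 3-ethoxy-1-{2-[2-(propan-2-yl)-1,3-dioxolan-2-yl]ethyl}cyclopent-2-en-1-ol (racemic) | CCOC1=CC(O)(CCC2(C(C)C)OCCO2)CC1 | intermediate
7 | 3-{2-[2-(propan-2-yl)-1,3-dioxolan-2-yl]ethyl}cyclopent-2-en-1-one | O=C1CCC(CCC2(C(C)C)OCCO2)=C1 | intermediate
8 | dimethylaluminium enolate of 9 (enolate double bond towards the quaternary carbon) | C[Al](C)OC1=C[C@](C)(CCC2(C(C)C)OCCO2)CC1 | intermediate
9 | (S)-3-methyl-3-{2-[2-(propan-2-yl)-1,3-dioxolan-2-yl]ethyl}cyclopentan-1-one | O=C1CC[C@@](C)(CCC2(C(C)C)OCCO2)C1 | intermediate
10 | trimethylsilyl enol ether of 9 (double bond away from the quaternary carbon) | C[Si](C)(C)OC1=CC[C@@](C)(CCC2(C(C)C)OCCO2)C1 | intermediate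
11 | (S)-4-methyl-4-{2-[2-(propan-2-yl)-1,3-dioxolan-2-yl]ethyl}cyclopent-2-en-1-one | O=C1C=C[C@@](C)(CCC2(C(C)C)OCCO2)C1 | intermediate
12 | (4S)-4-methyl-4-{2-[2-(propan-2-yl)-1,3-dioxolan-2-yl]ethyl}-6-oxabicyclo[3.1.0]hexan-2-one, both epoxide diastereomers | O=C1C2OC2[C@@](C)(CCC3(C(C)C)OCCO3)C1 | intermediate
13 | (S)-4-methyl-4-{2-[2-(propan-2-yl)-1,3-dioxolan-2-yl]ethyl}cyclopentane-1,3-dione | O=C1CC(=O)[C@@](C)(CCC2(C(C)C)OCCO2)C1 | intermediate
14 | allene (propa-1,2-diene) | C=C=C | starting material
15 | cyclobutanol photoadduct: 5-hydroxy-6-methylidenebicyclo[3.2.0]heptan-2-one core with the C6 methyl and side chain, cis-fused, cyclobutane centres unassigned | O=C1C[C@](C)(CCC2(C(C)C)OCCO2)C3(O)CC(=C)C13 | intermediate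
16 | (6S)-6-methyl-3-methylidene-6-{2-[2-(propan-2-yl)-1,3-dioxolan-2-yl]ethyl}cycloheptane-1,5-dione | O=C1CC(=C)CC(=O)[C@@](C)(CCC2(C(C)C)OCCO2)C1 | intermediate
17 | (6S)-3,6-dimethyl-6-{2-[2-(propan-2-yl)-1,3-dioxolan-2-yl]ethyl}cycloheptane-1,5-dione, C3 epimers | O=C1CC(C)CC(=O)[C@@](C)(CCC2(C(C)C)OCCO2)C1 | intermediate
18 | (6S)-3,6-dimethyl-6-(4-methyl-3-oxopentyl)cycloheptane-1,5-dione, C3 epimers | O=C1CC(C)CC(=O)[C@@](C)(CCC(=O)C(C)C)C1 | intermediate
19 | trans-fused ketol (6S,9R,10R), C3 epimers: C1 and C5 ketones, C9 hydroxyl cis to C6 methyl | O=C1CC(C)CC(=O)[C@@]2(C)CC[C@@](O)(C(C)C)[C@H]12 | intermediate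
20 | 1,9-diol (1S,6S,9R,10S), C3 epimers: C5 ketone, C1 hydroxyl anti to C9 hydroxyl | O[C@H]1CC(C)CC(=O)[C@@]2(C)CC[C@@](O)(C(C)C)[C@H]12 | intermediate
21 | 4-methoxybenzoyl chloride | COc1ccc(cc1)C(Cl)=O | starting material
22 | C1 4-methoxybenzoate of 20 (1S,6S,9R,10S), C3 epimers | COc1ccc(C(=O)O[C@H]2CC(C)CC(=O)[C@@]3(C)CC[C@@](O)(C(C)C)[C@H]23)cc1 | intermediate
23 | C5 trimethylsilyl enol ether and C9 trimethylsilyl ether of 22 | COc1ccc(C(=O)O[C@H]2CC(C)C=C(O[Si](C)(C)C)[C@@]3(C)CC[C@@](O[Si](C)(C)C)(C(C)C)[C@H]23)cc1 | intermediate
24 | C3=C4 enone (1S,6S,9R,10S): C5 ketone, C1 4-methoxybenzoate, C9 hydroxyl | COc1ccc(C(=O)O[C@H]2CC(C)=CC(=O)[C@@]3(C)CC[C@@](O)(C(C)C)[C@H]23)cc1 | intermediate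
25 | C5 allylic alcohol (1S,5S,6S,9R,10S), hydroxyl cis to C6 methyl | COc1ccc(C(=O)O[C@H]2CC(C)=C[C@H](O)[C@@]3(C)CC[C@@](O)(C(C)C)[C@H]23)cc1 | intermediate
26 | CNP0256979.3, (1S,5S,6S,9R,10S)-5-acetoxy-9-hydroxy-3,6-dimethyl-9-(propan-2-yl)hydroazul-3-en-1-yl 4-methoxybenzoate | COc1ccc(C(=O)O[C@H]2CC(C)=C[C@H](OC(C)=O)[C@@]3(C)CC[C@@](O)(C(C)C)[C@H]23)cc1 | target

## Step count and risks

Total: 14 steps. Longest linear sequence: 14 steps, from 1 to 26; compounds 4, 14 and 21 are purchased and enter in steps 2, 7 and 11.

**Step 7 (key step).** The most likely failure is secondary photochemistry. Product 16 is a β,γ-unsaturated ketone on both sides and can undergo acyl shift or decarbonylation once it competes with the enol for light. Slow addition or some head-to-tail addition are also possible. The fallback separates the photoaddition from the ring opening. It sets out from 13: O-acetylation (Ac2O, Et3N) should give the enol acetate F1, mainly the isomer acylated on the oxygen remote from the quaternary carbon. Irradiation with allene through Pyrex (λ > 300 nm, the classical enone–allene conditions, where only the enone chromophore absorbs) should give the isolable acetoxy methylenecyclobutane F2. K2CO3 in MeOH then removes the acetate, and the cyclobutanolate opens by retro-aldol to 16, where the route is rejoined. The minor enol acetate regioisomer converges on the same 16.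

**Step 9.** The most likely failure is loss of regio- and stereocontrol in a reversible aldol.
- The C8 enolate can add to C1, and the C4 enolate to C9, to give bridged ketols.
- Kinetic closure favours a cis ring fusion.
- Prolonged equilibration leads to dehydration.

The fallback uses the dehydration. It sets out from 18: forcing conditions (KOH, MeOH, 60 °C) should funnel all material to the bicyclic enone F3, because only the C10-to-C9 mode can lose water without forming a bridgehead alkene. Nucleophilic epoxidation (H2O2, NaOH, MeOH) is expected from the face of the small C6 methyl rather than the face covered by the C5 arm of the seven-membered ring, giving the epoxy ketone F4. SmI2 (THF/MeOH, −78 °C) cleaves the Cα–O bond with retention at C9. Protonation of the C10 samarium enolate, with DBU equilibration if needed, should then give 19, where the route is rejoined.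

**Step 3.** The most likely failure is insufficient enantioselectivity, since five-membered enones are the hardest ring size for this reaction; Lewis-acid opening of the dioxolane by the aluminium reagent is also possible. The fallback reverses the roles of the two substituents at C6 and uses no aluminium. It sets out from Grignard reagent 5, which is added to purchased 3-methylcyclopent-2-en-1-one (CC1=CC(=O)CC1) under Cu(OTf)2 and a chiral N-heterocyclic carbene ligand in Et2O at low temperature. This should give 9 directly, with the ligand antipode chosen for the (S) centre. No new compound is made.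

**Step 10.** The most likely failure is poor facial selectivity: the hindered tertiary C9 hydroxyl may exchange onto boron too slowly, so that undirected hydride delivery competes. The fallback replaces the transient boron link by a covalent silicon tether. It sets out from 19: silylation with (HMe2Si)2NH should give the hydridosilyl ether F5. Fluoride- or SnCl4-promoted intramolecular hydrosilylation of the C1 carbonyl delivers hydride from the face of the C9 oxygen and should give the cyclic siloxane F6. K2CO3 in MeOH releases diol 20, where the route is rejoined.

**Step 12.** The most likely failure is incomplete enol silane formation at the neopentyl C5 ketone, or palladium-induced side reactions on a substrate carrying an ester and a silylated tertiary alcohol. The fallback is halogenation followed by elimination. It sets out from 22: PhNMe3Br3 in THF should brominate C4, the only enolisable position of the C5 ketone, to give the α-bromo ketone F7. Li2CO3 and LiBr in DMF at 110 °C should eliminate HBr to give 24, where the route is rejoined.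

## Further compounds

F1 | step 7 | (S)-4-methyl-3-oxo-4-{2-[2-(propan-2-yl)-1,3-dioxolan-2-yl]ethyl}cyclopent-1-en-1-yl acetate | CC(=O)OC1=CC(=O)[C@@](C)(CCC2(C(C)C)OCCO2)C1
F2 | step 7 | acetoxy methylenecyclobutane photoadduct (bicyclo[3.2.0]heptan-2-one, acetate on the ring-fusion carbon remote from the quaternary centre, methylidene on the carbon next to the other ring-fusion carbon; cyclobutane centres unassigned) | O=C1C2C(=C)CC2(OC(C)=O)C[C@]1(C)CCC3(C(C)C)OCCO3
F3 | step 9 | bicyclic enone, C9=C10 alkene conjugated with the C1 ketone, C5 ketone, (6S), C3 epimers | O=C1CC(C)CC(=O)[C@@]2(C)CCC(C(C)C)=C12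
F4 | step 9 | C9,C10-epoxide of F3 with the oxygen on the face of the C6 methyl | O=C1CC(C)CC(=O)[C@@]2(C)CC[C@]3(C(C)C)O[C@]123
F0 | step 3 | none | none
F5 | step 10 | C9 dimethylsilyl (Si–H) ether of 19 | O=C1CC(C)CC(=O)[C@@]2(C)CC[C@@](O[SiH](C)C)(C(C)C)[C@H]12
F6 | step 10 | cyclic dimethylsiloxane bridging the C1 and C9 oxygens, C1 configured as in 20 | C[Si]1(C)O[C@H]2CC(C)CC(=O)[C@@]3(C)CC[C@@](O1)(C(C)C)[C@H]23
F7 | step 12 | C4-bromo derivative of 22 (C3 and C4 unassigned) | COc1ccc(C(=O)O[C@H]2CC(C)C(Br)C(=O)[C@@]3(C)CC[C@@](O)(C(C)C)[C@H]23)cc1
A1 | alternative 1 | methyl 2-[(benzyloxy)methyl]-2-methyl-5-(prop-1-en-2-yl)cyclopentane-1-carboxylate, stereochemistry as in the SMILES | COC(=O)[C@H]1[C@H](C(C)=C)CC[C@]1(C)COCc1ccccc1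
A2 | alternative 2 | 3-(dimethoxymethyl)-2-[(Z)-1-hydroxy-4-iodo-3-methylbut-3-en-1-yl]-3-methylcyclopentan-1-one, stereochemistry as in the SMILES | O[C@@H](C/C(C)=C\I)[C@H]1C(=O)CC[C@]1(C)C(OC)OC
A3 | alternative 3 | bicyclic cycloheptadiene with C1 tert-butyldimethylsilyl enol ether, C9 trimethylsilyl ether, C5 acetate and C6 quaternary methyl | CC(C)(C)[Si](C)(C)OC1=C2[C@](O[Si](C)(C)C)(C(C)C)CC[C@]2(C)[C@@H](OC(C)=O)C=C(C)C1
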